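**Retrosynthetic overview**
1. The quinone comes from a 3,5-dialkylphenol, which comes from a plain m-tolyl group by late C–H borylation/oxidation. The acid comes from its methyl ester.
2. The C13 methyl comes from a C13 ketone (methylenation, then hydrogenation). C14 (quaternary) and the C8–H come from reductive benzylation of a decalin enone with 3-methylbenzyl bromide.
3. The C5 isopropylidene comes from a C5 ketone through a spiro-β-lactone that loses CO2.
4. Ring B comes from ring expansion of a 1-vinylcyclopentanol. A radical carboalkylation builds the propanoate chain, and a semipinacol shift of the quaternary C9 turns the five-membered ring into the six-membered one.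
5. The hydrindenedione comes from 2-methylcyclopentane-1,3-dione and ethyl vinyl ketone. Ring order: cyclopentane (bought), ring C (aldol), ring B (expansion of the cyclopentane), quinone last.

Assumption: locants follow diterpene numbering. C10 is the CH carrying the propanoate chain, C5 the ring carbon carrying the isopropylidene, C9 the angular C–CH3, C8 the angular C–H, C14 the quaternary C(CH3)(CH2Ar), and C13 the CH–CH3. β is the face of the C9 methyl.

**Step 1**
Reactants: 1 2-methylcyclopentane-1,3-dione; 2 pent-1-en-3-one (ethyl vinyl ketone)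
Product: 3 2-methyl-2-(3-oxopentyl)cyclopentane-1,3-dione
Conditions: H2O, AcOH (cat.), 75 °C
Reagents that add atoms: none
Why: Michael addition of the acidic 1,3-dione to the enone stops cleanly at the achiral triketone under mildly acidic aqueous conditions.

**Step 2**
Reactants: 3 2-methyl-2-(3-oxopentyl)cyclopentane-1,3-dione
Product: 4 (7aR)-4,7a-dimethyl-2,3,7,7a-tetrahydro-1H-indene-1,5(6H)-dione
Conditions: D-phenylalanine (1.0 equiv), (1R)-(–)-camphor-10-sulfonic acid (0.5 equiv), DMF, 30 → 70 °C; recrystallise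
Reagents that add atoms: none
Why: This is a Hajos–Parrish–Eder–Sauer–Wiechert enamine aldol condensation, in which a primary amino acid handles the hindered ethyl ketone and the D-series catalyst desymmetrises the dione to set C9 as (7aR).

**Step 3**
Reactants: 4 (7aR)-4,7a-dimethyl-2,3,7,7a-tetrahydro-1H-indene-1,5(6H)-dione; 5 vinylmagnesium bromide
Product: 6 (1S,7aR)-1-ethenyl-1-hydroxy-4,7a-dimethyl-1,2,3,6,7,7a-hexahydro-5H-inden-5-one (OH cis to the angular methyl)
Conditions: 5 (1.3 equiv), LaCl3·2LiCl (0.3 equiv), THF, –78 °C; H2O quench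
Reagents that add atoms: none
Why: The lanthanide-assisted Grignard 1,2-addition picks the saturated cyclopentanone over the tetrasubstituted vinylogous enone carbonyl and attacks anti to the angular methyl (as on 17-oxo steroids), giving a carbinol centre that step 4 erases again.

**Step 4**
Reactants: 6 (1S,7aR)-1-ethenyl-1-hydroxy-4,7a-dimethyl-1,2,3,6,7,7a-hexahydro-5H-inden-5-one; 7 methyl iodoacetate
Product: 9 methyl 3-[(1S,8aS)-5,8a-dimethyl-2,6-dioxo-1,2,3,4,6,7,8,8a-octahydronaphthalen-1-yl]propanoate, via iodohydrin 8 (not isolated)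
Conditions: 7 (1.2 equiv), Et3B (0.2 equiv)/air, CH2Cl2, rt; then AgOTf (1.5 equiv), 2,6-di-tert-butyl-4-methylpyridine (1.5 equiv), –40 °C → rt; then DBU (0.2 equiv), rt
Reagents that add atoms: none
Why: Proposed new method: the electrophilic •CH2CO2Me radical adds to the free vinyl terminus (C1–C2 bond) and iodine transfer places a leaving group on C10 next to the tertiary carbinol, after which Ag(I) abstracts iodide while the antiperiplanar C5–C9 bond (quaternary carbon, best migrating group) shifts to C10 and C5 becomes the ketone (cyclopentanol → cyclohexanone), and DBU then equilibrates C10 to the equatorial β-chain, the stable epimer of 17a-alkyl-D-homo-17-oxo steroids; the closest known reaction types are iodine-atom-transfer radical addition, the Tiffeneau iodohydrin/Ag+ semipinacol, D-homoannulation of 17-hydroxy-20-X pregnanes and photoredox alkylative semipinacol expansion of 1-(1-arylvinyl)cycloalkanols, which have not been merged on an unactivated vinyl carbinol of a cyclopentane.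

**Step 5**
Reactants: 9 methyl 3-[(1S,8aS)-5,8a-dimethyl-2,6-dioxo-1,2,3,4,6,7,8,8a-octahydronaphthalen-1-yl]propanoate
Product: 11 methyl 3-[(1R,8aS)-5,8a-dimethyl-6-oxo-2-(propan-2-ylidene)-1,2,3,4,6,7,8,8a-octahydronaphthalen-1-yl]propanoate, via spiro-β-lactone 10 (not isolated)
Conditions: phenyl 2-methylpropanoate (1.5 equiv), LDA (1.5 equiv), THF, –90 °C; add 9, –90 → 0 °C; H2O; crude 10, SiO2, toluene, 110 °C
Reagents that add atoms: phenyl 2-methylpropanoate CC(C)C(=O)Oc1ccccc1
Why: In this β-lactone olefination the weakly basic phenyl ester enolate adds to the only saturated ketone from the equatorial α-side (the axial β-side is blocked by the C9 methyl) without enolising C10, the aldolate closes irreversibly to the β-lactone, and thermal loss of CO2 places the strained tetrasubstituted alkene regiospecifically.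

**Step 6**
Reactants: 12 1,3-dimethylbenzene (m-xylene)
Product: 13 1-(bromomethyl)-3-methylbenzene
Conditions: NBS (0.9 equiv), AIBN (cat.), PhCF3, reflux; distil
Reagents that add atoms: N-bromosuccinimide O=C1CCC(=O)N1Br
Why: Wohl–Ziegler benzylic bromination stops at the monobromide when NBS is sub-stoichiometric.

**Step 7**
Reactants: 11 methyl 3-[(1R,8aS)-5,8a-dimethyl-6-oxo-2-(propan-2-ylidene)-1,2,3,4,6,7,8,8a-octahydronaphthalen-1-yl]propanoate; 13 1-(bromomethyl)-3-methylbenzene
Product: 15 methyl 3-[(1S,4aS,5R,8aS)-5,8a-dimethyl-5-[(3-methylphenyl)methyl]-6-oxo-2-(propan-2-ylidene)decahydronaphthalen-1-yl]propanoate, via lithium enolate 14 (not isolated)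
Conditions: Li (2.2 equiv), H2O (1.0 equiv), NH3–THF, –78 °C, 15 min; isoprene; 13 (3 equiv), –78 → –33 °C
Reagents that add atoms: none
Why: In this Stork reductive alkylation, axial protonation of the β-carbanion gives the trans-decalin (8α-H) and the regiospecific enolate is benzylated on the α-face away from the axial C9 methyl, which sets C14 (β-CH3, α-CH2Ar) as in the avarol/ilimaquinone series, while the enone takes up electrons far faster than the isolated ester.

**Step 8**
Reactants: 15 methyl 3-[(1S,4aS,5R,8aS)-5,8a-dimethyl-5-[(3-methylphenyl)methyl]-6-oxo-2-(propan-2-ylidene)decahydronaphthalen-1-yl]propanoate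
Product: 16 methyl 3-[(1S,4aS,5R,8aS)-5,8a-dimethyl-6-methylidene-5-[(3-methylphenyl)methyl]-2-(propan-2-ylidene)decahydronaphthalen-1-yl]propanoate
Conditions: Ph3PCH3Br (3 equiv), KHMDS (2.8 equiv), THF, 0 → 60 °C
Reagents that add atoms: methyltriphenylphosphonium bromide C[P+](c1ccccc1)(c1ccccc1)c1ccccc1.[Br-]
Why: Wittig methylenation is proven on this type of decalone flanked by a quaternary carbon, and the ketone reacts ahead of the ester.

**Step 9**
Reactants: 16 methyl 3-[(1S,4aS,5R,8aS)-5,8a-dimethyl-6-methylidene-5-[(3-methylphenyl)methyl]-2-(propan-2-ylidene)decahydronaphthalen-1-yl]propanoate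
Product: 17 methyl 3-[(1S,4aR,5S,6R,8aR)-5,6,8a-trimethyl-5-[(3-methylphenyl)methyl]-2-(propan-2-ylidene)decahydronaphthalen-1-yl]propanoate
Conditions: H2 (1 atm), PtO2 (5 mol %), EtOAc, rt
Reagents that add atoms: none
Why: Heterogeneous hydrogenation reduces only the 1,1-disubstituted alkene (the tetrasubstituted alkene and the arene are inert) and delivers H2 from the α-face opposite the axial C14 methyl, giving the equatorial 13β-methyl.

**Step 10**
Reactants: 17 methyl 3-[(1S,4aR,5S,6R,8aR)-5,6,8a-trimethyl-5-[(3-methylphenyl)methyl]-2-(propan-2-ylidene)decahydronaphthalen-1-yl]propanoate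
Product: 20 3-[(1S,4aR,5S,6R,8aR)-5-[(3-hydroxy-5-methylphenyl)methyl]-5,6,8a-trimethyl-2-(propan-2-ylidene)decahydronaphthalen-1-yl]propanoic acid, via aryl boronate 18 (not isolated), via phenol ester 19 (not isolated)
Conditions: [Ir(OMe)(cod)]2 (2 mol %), dtbpy (4 mol %), B2pin2 (0.6 equiv), THF, 80 °C; then 2 M NaOH, 30 % H2O2, THF–MeOH, 0 → 40 °C; 1 M HCl to pH 3
Reagents that add atoms: bis(pinacolato)diboron CC1(C)OB(OC1(C)C)B1OC(C)(C)C(C)(C)O1; hydrogen peroxide OO; sodium hydroxide [Na+].[OH-]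
Why: Sterically controlled iridium C–H borylation can only reach the position meta to both alkyl groups, and basic peroxide converts C–B to C–OH while the same hydroxide saponifies the unhindered methyl ester.

**Step 11**
Reactants: 20 3-[(1S,4aR,5S,6R,8aR)-5-[(3-hydroxy-5-methylphenyl)methyl]-5,6,8a-trimethyl-2-(propan-2-ylidene)decahydronaphthalen-1-yl]propanoic acid
Product: 21 target
Conditions: salcomine (10 mol %), O2 (1 atm), MeCN, rt
Reagents that add atoms: dioxygen O=O
Why: Co(salen)/O2 oxidation of a para-unsubstituted 3,5-dialkylphenol gives the 2,6-dialkyl-1,4-benzoquinone under neutral conditions that spare the alkene, the acid and all stereocentres.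

**Compound list**
1 | 2-methylcyclopentane-1,3-dione | CC1C(=O)CCC1=O | starting material
2 | pent-1-en-3-one | CCC(=O)C=C | starting material
3 | 2-methyl-2-(3-oxopentyl)cyclopentane-1,3-dione | CCC(=O)CCC1(C)C(=O)CCC1=O | intermediate
4 | (7aR)-4,7a-dimethyl-2,3,7,7a-tetrahydro-1H-indene-1,5(6H)-dione | CC1=C2CCC(=O)[C@]2(C)CCC1=O | intermediate
5 | vinylmagnesium bromide | C=C[Mg]Br | starting material
6 | (1S,7aR)-1-ethenyl-1-hydroxy-4,7a-dimethyl-1,2,3,6,7,7a-hexahydro-5H-inden-5-one | CC1=C2CC[C@](O)(C=C)[C@]2(C)CCC1=O | intermediate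
7 | methyl iodoacetate | COC(=O)CI | starting material
8 | iodohydrin: methyl 4-[(1R,7aR)-1-hydroxy-4,7a-dimethyl-5-oxo-2,3,5,6,7,7a-hexahydro-1H-inden-1-yl]-4-iodobutanoate (both C–I epimers) | CC1=C2CC[C@](O)(C(I)CCC(=O)OC)[C@]2(C)CCC1=O | intermediate
9 | methyl 3-[(1S,8aS)-5,8a-dimethyl-2,6-dioxo-1,2,3,4,6,7,8,8a-octahydronaphthalen-1-yl]propanoate | CC1=C2CCC(=O)[C@@H](CCC(=O)OC)[C@]2(C)CCC1=O | intermediate
10 | spiro-β-lactone of 9: 3,3-dimethyloxetan-2-one spiro-joined at C5 (lactone O on the β face, CMe2 on the α face) | CC1=C2CC[C@@]3(OC(=O)C3(C)C)[C@@H](CCC(=O)OC)[C@]2(C)CCC1=O | intermediate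
11 | methyl 3-[(1R,8aS)-5,8a-dimethyl-6-oxo-2-(propan-2-ylidene)-1,2,3,4,6,7,8,8a-octahydronaphthalen-1-yl]propanoate | CC1=C2CCC(=C(C)C)[C@@H](CCC(=O)OC)[C@]2(C)CCC1=O | intermediate
12 | 1,3-dimethylbenzene | Cc1cccc(C)c1 | starting material
13 | 1-(bromomethyl)-3-methylbenzene | Cc1cccc(CBr)c1 | intermediate
14 | lithium enolate C13(OLi)=C14(CH3) of the trans-decalone (8α-H) | [Li+].[O-]C1=C(C)[C@H]2CCC(=C(C)C)[C@@H](CCC(=O)OC)[C@]2(C)CC1 | intermediate
15 | methyl 3-[(1S,4aS,5R,8aS)-5,8a-dimethyl-5-[(3-methylphenyl)methyl]-6-oxo-2-(propan-2-ylidene)decahydronaphthalen-1-yl]propanoate | Cc1cccc(C[C@]2(C)[C@H]3CCC(=C(C)C)[C@@H](CCC(=O)OC)[C@]3(C)CCC2=O)c1 | intermediate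
16 | methyl 3-[(1S,4aS,5R,8aS)-5,8a-dimethyl-6-methylidene-5-[(3-methylphenyl)methyl]-2-(propan-2-ylidene)decahydronaphthalen-1-yl]propanoate | Cc1cccc(C[C@]2(C)[C@H]3CCC(=C(C)C)[C@@H](CCC(=O)OC)[C@]3(C)CCC2=C)c1 | intermediate
17 | methyl 3-[(1S,4aR,5S,6R,8aR)-5,6,8a-trimethyl-5-[(3-methylphenyl)methyl]-2-(propan-2-ylidene)decahydronaphthalen-1-yl]propanoate | Cc1cccc(C[C@]2(C)[C@H]3CCC(=C(C)C)[C@@H](CCC(=O)OC)[C@]3(C)CC[C@H]2C)c1 | intermediate
18 | aryl boronate: 17 carrying Bpin at the arene position meta to both alkyl groups | Cc1cc(B4OC(C)(C)C(C)(C)O4)cc(C[C@]2(C)[C@H]3CCC(=C(C)C)[C@@H](CCC(=O)OC)[C@]3(C)CC[C@H]2C)c1 | intermediate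
19 | methyl 3-[(1S,4aR,5S,6R,8aR)-5-[(3-hydroxy-5-methylphenyl)methyl]-5,6,8a-trimethyl-2-(propan-2-ylidene)decahydronaphthalen-1-yl]propanoate | Cc1cc(O)cc(C[C@]2(C)[C@H]3CCC(=C(C)C)[C@@H](CCC(=O)OC)[C@]3(C)CC[C@H]2C)c1 | intermediate
20 | 3-[(1S,4aR,5S,6R,8aR)-5-[(3-hydroxy-5-methylphenyl)methyl]-5,6,8a-trimethyl-2-(propan-2-ylidene)decahydronaphthalen-1-yl]propanoic acid | Cc1cc(O)cc(C[C@]2(C)[C@H]3CCC(=C(C)C)[C@@H](CCC(=O)O)[C@]3(C)CC[C@H]2C)c1 | intermediate
21 | 3-[(1S,4aR,5S,6R,8aR)-5,6,8a-trimethyl-5-[(5-methyl-3,6-dioxocyclohexa-1,4-dien-1-yl)methyl]-2-(propan-2-ylidene)decahydronaphthalen-1-yl]propanoic acid | CC1=CC(=O)C=C(C[C@]2(C)[C@H]3CCC(=C(C)C)[C@@H](CCC(=O)O)[C@]3(C)CC[C@H]2C)C1=O | target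

**Total steps:** 11. **Longest linear sequence:** 10 (steps 1–5 and 7–11).

**Steps most likely to fail**

*Step 4 (the proposed step).* There are three risks. The γ-iodo ester may lactonise, the iodohydrin may close to the epoxide, or C6 may migrate instead of C9, because C9 is attached to the electron-poor enone carbon. The fallback uses known chemistry, sets out from 6 and returns at 9. Hydroxyl-directed epoxidation of the vinyl group (VO(acac)2, t-BuOOH) gives the epoxy alcohol F1. The established Lewis-acid semipinacol rearrangement of 2,3-epoxy alcohols (BF3·OEt2, CH2Cl2, –78 °C) moves C9 to C10 and gives the ring-expanded β-hydroxy ketone F2. MsCl/Et3N converts this into the mesylate F3, and DBU eliminates it to the α-methylene ketone F4. A Mukaiyama–Michael addition of 1-methoxy-1-(trimethylsilyloxy)ethene (cat. TMSOTf) to this reactive exocyclic enone gives the silyl enol ether F5. Dilute acid followed by DBU then delivers 9.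

*Step 5.* The tertiary enolate may not add to the hindered C5 ketone. The fallback sets out from 9 and returns at 11, and replaces the bulky sp3 nucleophile by a small sp2 one. Isopropenylmagnesium bromide/LaCl3·2LiCl (–78 °C) gives the tertiary allylic alcohol F6. Ionic reduction (Et3SiH, BF3·OEt2, CH2Cl2, –78 °C) then delivers hydride to the unhindered CH2 end of the allyl cation and leaves the tetrasubstituted alkene of 11.

*Step 7.* The methyl ester may be attacked under dissolving-metal conditions. The fallback sets out from 11 and returns at 15, and carries the chain through the reduction as an inert carboxylate. LiOH (THF–H2O) gives the enone acid F7. Li/NH3 (3.2 equiv Li) followed by 13 gives the benzylated keto acid F8, and MeI/K2CO3 (DMF) restores the ester 15.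

**Further compounds**
F1 | step 4 | (1R,7aR)-1-hydroxy-4,7a-dimethyl-1-(oxiran-2-yl)-1,2,3,6,7,7a-hexahydro-5H-inden-5-one | CC1=C2CC[C@](O)(C3CO3)[C@]2(C)CCC1=O
F2 | step 4 | (8aS)-1-(hydroxymethyl)-5,8a-dimethyl-3,4,8,8a-tetrahydronaphthalene-2,6(1H,7H)-dione | CC1=C2CCC(=O)C(CO)[C@]2(C)CCC1=O
F3 | step 4 | methanesulfonate of F2 | CC1=C2CCC(=O)C(COS(C)(=O)=O)[C@]2(C)CCC1=O
F4 | step 4 | (8aR)-5,8a-dimethyl-1-methylidene-3,4,8,8a-tetrahydronaphthalene-2,6(1H,7H)-dione | CC1=C2CCC(=O)C(=C)[C@]2(C)CCC1=O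
F5 | step 4 | C5 trimethylsilyl enol ether of 9 (C5=C10 double bond) | CC1=C2CCC(O[Si](C)(C)C)=C(CCC(=O)OC)[C@]2(C)CCC1=O
F6 | step 5 | C5 tertiary allylic alcohol from 9 (β-OH, α-isopropenyl) | CC1=C2CC[C@](O)(C(C)=C)[C@@H](CCC(=O)OC)[C@]2(C)CCC1=O
F7 | step 7 | 3-[(1R,8aS)-5,8a-dimethyl-6-oxo-2-(propan-2-ylidene)-1,2,3,4,6,7,8,8a-octahydronaphthalen-1-yl]propanoic acid | CC1=C2CCC(=C(C)C)[C@@H](CCC(=O)O)[C@]2(C)CCC1=O
F8 | step 7 | 3-[(1S,4aS,5R,8aS)-5,8a-dimethyl-5-[(3-methylphenyl)methyl]-6-oxo-2-(propan-2-ylidene)decahydronaphthalen-1-yl]propanoic acid | Cc1cccc(C[C@]2(C)[C@H]3CCC(=C(C)C)[C@@H](CCC(=O)O)[C@]3(C)CCC2=O)c1
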